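**Plan**

- Cuts: the depside ester bond (ring A carboxyl carbon to the 4-oxygen of ring B) is cut first, giving a ring A acid and benzyl orsellinate. Ring A is then taken back to its 5,6-dihydro level, a cyclohexane-1,3-dione, and opened at ring bonds C1–C6 and C2–C3 into dimethyl malonate and an E-enone. The enone C=C is cut to an aldehyde derived from methyl 3-oxodecanoate.
- Enabling feature: in ring A the carboxyl-bearing C1 lies between C2–OH and C6–CH2, with the second oxygen on C4. C1 with its two carbonyl carbons (ester carbon and C2) is therefore a malonate, C3–C4(O) is the acetyl end of a methyl ketone, and C5–C6 is its enone double bond. In the resulting 2,4-dioxocyclohexane-1-carboxylate the C2 oxygen belongs to the chelated keto ester and the C4 oxygen to a free vinylogous acid, which later tells C2–OH from C4–OMe.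
- Forward order: the side chain with its ketone masked as a dioxolane is made first (steps 1–3). Ring A is closed in step 4 and aromatized in steps 5–6. Its acid is freed (step 7) and joined in step 9 to ring B (orsellinic acid, benzylated in step 8). The ketone and the ring B acid are unmasked last (steps 10–11).
- Stereochemistry: the target has no stereocentre. The two sp3 centres created in step 4 are racemic and transient and vanish on aromatization. The E geometry of the enone (stabilized ylide) is consumed in the conjugate addition.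
- Remark: the ketone stays a dioxolane from step 1 to step 10, because a free 2-oxononyl ketone beside the ring A ester or activated acid would enol-lactonize to an isocoumarin. For the same reason ring A is aromatized without strong acid (enol ether, then selenoxide dehydrogenation).

Key step: step 4

**Route**

Step 1
Reactants: 1 methyl 3-oxodecanoate
Product: 2 methyl 2-(2-heptyl-1,3-dioxolan-2-yl)acetate
Conditions: HOCH2CH2OH, p-TsOH·H2O (cat.), toluene, reflux, Dean–Stark
Reagents that add atoms: ethylene glycol, OCCO
Why: Acid-catalysed ketalization of the ketone of a β-keto ester with azeotropic removal of water is routine, leaves the ester untouched and masks the future side-chain ketone against hydride, ylide and base.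

Step 2
Reactants: 2 methyl 2-(2-heptyl-1,3-dioxolan-2-yl)acetate
Product: 4 2-(2-heptyl-1,3-dioxolan-2-yl)acetaldehyde, via aluminium hemiacetal 3 (not isolated)
Conditions: i-Bu2AlH (1.05 equiv), CH2Cl2, −78 °C; MeOH quench, aq. KNaC4H4O6 (potassium sodium tartrate), rt
Reagents that add atoms: none
Why: Partial ester reduction with one equivalent of i-Bu2AlH at −78 °C should stop at the tetrahedral aluminium hemiacetal 3, held by chelation to a dioxolane oxygen, which releases the aldehyde only on aqueous work-up, so over-reduction to the alcohol is held back.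

Step 3
Reactants: 4 2-(2-heptyl-1,3-dioxolan-2-yl)acetaldehyde; 5 1-(triphenylphosphoranylidene)propan-2-one
Product: 6 (E)-5-(2-heptyl-1,3-dioxolan-2-yl)pent-3-en-2-one
Conditions: THF, reflux
Reagents that add atoms: none
Why: Wittig olefination with the ketone-stabilized ylide 5 is reversible up to the oxaphosphetane and should therefore deliver the E-enone, and its neutral conditions do not trigger β-elimination of the ketal aldehyde.

Step 4
Reactants: 6 (E)-5-(2-heptyl-1,3-dioxolan-2-yl)pent-3-en-2-one; 7 dimethyl malonate
Product: 9 methyl 6-[(2-heptyl-1,3-dioxolan-2-yl)methyl]-2,4-dioxocyclohexane-1-carboxylate, via Michael adduct 8 (not isolated)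
Conditions: NaOMe (1.05 equiv), 7 (1.15 equiv), MeOH, 0 °C to rt, then reflux; cold 1 M HCl to pH 4
Reagents that add atoms: none
Why: Sodium dimethyl malonate adds in 1,4-fashion to the β-carbon of enone 6 (ring bond C1–C6) to give keto diester 8, whose methyl ketone enolate, formed by proton exchange, attacks one malonate ester carbonyl and expels methoxide (ring bond C2–C3); the expelled methoxide deprotonates the new 1,3-dione, which pulls the reversible sequence to the product. The closest known reaction type is the Michael–Claisen annulation of malonates with alk-3-en-2-ones to 6-alkyl-2,4-dioxocyclohexane-1-carboxylates, the classical dihydroresorcylate synthesis. The one ring closes by a 6-exo-trig acyl substitution; closure from the other ketone α-carbon would give a four-membered ring and does not compete, so the order of the two events fixes the C1-ester, C2/C4-dioxo, C6-alkyl pattern. The new sp3 centres C1 and C6 form racemic and epimerizable under the basic conditions and need no control, because both become sp2 on aromatization. The selectivity needed is conjugate addition ahead of deprotonation of the γ-CH2 between alkene and ketal carbon, which could open the dioxolane by vinylogous β-elimination or move the double bond out of conjugation; it is secured by the soft malonate anion, a slight excess of malonate over NaOMe so that little free methoxide remains, and completion of the Michael addition at 0 °C to rt before heating for the Claisen closure. The dioxolane is inert to methoxide and should survive the brief cold acidification that releases the vinylogous acid.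

Step 5
Reactants: 9 methyl 6-[(2-heptyl-1,3-dioxolan-2-yl)methyl]-2,4-dioxocyclohexane-1-carboxylate
Product: 10 methyl 6-[(2-heptyl-1,3-dioxolan-2-yl)methyl]-4-methoxy-2-oxocyclohex-3-ene-1-carboxylate
Conditions: HC(OMe)3 (3 equiv), camphorsulfonic acid (cat.), CH2Cl2–MeOH (20:1), 0 °C to rt; Et3N quench
Reagents that add atoms: trimethyl orthoformate, COC(OC)OC; methanol, CO
Why: Acid-catalysed enol etherification of a cyclic vinylogous acid (methanol as nucleophile, trimethyl orthoformate as water scavenger) should put the methyl on the C4 oxygen, the less hindered one whose partner C2 carbonyl then stays conjugated and hydrogen-bonded with the C1 ester, while the absence of water and the small amount of methanol leave the dioxolane in place.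

Step 6
Reactants: 10 methyl 6-[(2-heptyl-1,3-dioxolan-2-yl)methyl]-4-methoxy-2-oxocyclohex-3-ene-1-carboxylate
Product: 13 methyl 2-[(2-heptyl-1,3-dioxolan-2-yl)methyl]-6-hydroxy-4-methoxybenzoate, via selenide 11 (not isolated), via selenoxide 12 (not isolated)
Conditions: NaH, THF, 0 °C; PhSeCl, −78 to 0 °C; then 30% H2O2, pyridine, CH2Cl2, 0 °C to rt
Reagents that add atoms: none
Why: Selenoxide dehydrogenation of a β-keto ester: the sodium enolate is selenenylated at C1 anti to the C6 substituent to give 11, oxidation gives selenoxide 12, which undergoes syn-elimination with the cis C6–H, and the resulting cross-conjugated dienone tautomerizes to the phenol, all under basic to neutral conditions that spare the ketal.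

Step 7
Reactants: 13 methyl 2-[(2-heptyl-1,3-dioxolan-2-yl)methyl]-6-hydroxy-4-methoxybenzoate
Product: 14 2-[(2-heptyl-1,3-dioxolan-2-yl)methyl]-6-hydroxy-4-methoxybenzoic acid
Conditions: KOH, DMSO–H2O (4:1), 80 °C; then 1 M HCl to pH 4, 0 °C
Reagents that add atoms: potassium hydroxide, [K+].[OH-]
Why: Saponification of a hindered 2,6-disubstituted methyl salicylate needs hydroxide in hot aqueous DMSO, conditions to which the dioxolane and the aryl methyl ether are inert, and cold acidification only to pH 4 avoids ketal hydrolysis and decarboxylation of the free acid.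

Step 8
Reactants: 15 orsellinic acid
Product: 16 benzyl orsellinate
Conditions: BnBr, KHCO3, DMF, rt
Reagents that add atoms: benzyl bromide, BrCc1ccccc1
Why: KHCO3 deprotonates only the carboxylic acid, and SN2 alkylation of the carboxylate with benzyl bromide at room temperature should give the benzyl ester without touching the phenols or provoking decarboxylation.

Step 9
Reactants: 14 2-[(2-heptyl-1,3-dioxolan-2-yl)methyl]-6-hydroxy-4-methoxybenzoic acid; 16 benzyl orsellinate
Product: 17 benzyl 4-({2-[(2-heptyl-1,3-dioxolan-2-yl)methyl]-6-hydroxy-4-methoxybenzoyl}oxy)-2-hydroxy-6-methylbenzoate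
Conditions: DCC, DMAP (cat.), CH2Cl2, 0 °C to rt
Reagents that add atoms: none
Why: Carbodiimide esterification with DMAP as acyl-transfer catalyst (Steglich esterification) should acylate the free 4-OH of 16, since the 2-OH groups of both partners are hydrogen-bonded to their ortho carbonyls and flanked, hence poorly nucleophilic, and the dioxolane prevents the side-chain ketone from enol-lactonizing onto the activated carboxyl.

Step 10
Reactants: 17 benzyl 4-({2-[(2-heptyl-1,3-dioxolan-2-yl)methyl]-6-hydroxy-4-methoxybenzoyl}oxy)-2-hydroxy-6-methylbenzoate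
Product: 18 benzyl 2-hydroxy-4-{[2-hydroxy-4-methoxy-6-(2-oxononyl)benzoyl]oxy}-6-methylbenzoate
Conditions: 1 M aq. HCl, THF, rt
Reagents that add atoms: water, O
Why: Hydrolysis of a dialkyl-ketone dioxolane via its oxocarbenium ion is far faster in dilute aqueous acid at room temperature than hydrolysis of the benzyl and aryl esters or enol-lactonization of the freed ketone onto the depside ester.

Step 11
Reactants: 18 benzyl 2-hydroxy-4-{[2-hydroxy-4-methoxy-6-(2-oxononyl)benzoyl]oxy}-6-methylbenzoate
Product: 19 2-hydroxy-4-{[2-hydroxy-4-methoxy-6-(2-oxononyl)benzoyl]oxy}-6-methylbenzoic acid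
Conditions: H2 (1 atm), 10% Pd/C, EtOAc, rt
Reagents that add atoms: none
Why: Hydrogenolysis of the benzylic C–O bond of the benzyl ester over Pd/C is neutral and leaves the aryl ester, the dialkyl ketone, the methyl ether and the phenols unchanged.

**Compound list**

1 | methyl 3-oxodecanoate | CCCCCCCC(=O)CC(=O)OC | starting material
2 | methyl 2-(2-heptyl-1,3-dioxolan-2-yl)acetate | CCCCCCCC1(CC(=O)OC)OCCO1 | intermediate
3 | 2-{2-[(diisobutylalumanyl)oxy]-2-methoxyethyl}-2-heptyl-1,3-dioxolane (aluminium hemiacetal, racemic) | CCCCCCCC1(CC(OC)O[Al](CC(C)C)CC(C)C)OCCO1 | intermediate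
4 | 2-(2-heptyl-1,3-dioxolan-2-yl)acetaldehyde | CCCCCCCC1(CC=O)OCCO1 | intermediate
5 | 1-(triphenylphosphoranylidene)propan-2-one | CC(=O)C=P(c1ccccc1)(c1ccccc1)c1ccccc1 | starting material
6 | (E)-5-(2-heptyl-1,3-dioxolan-2-yl)pent-3-en-2-one | CC(=O)/C=C/CC1(CCCCCCC)OCCO1 | intermediate
7 | dimethyl malonate | COC(=O)CC(=O)OC | starting material
8 | dimethyl 2-[1-(2-heptyl-1,3-dioxolan-2-yl)-4-oxopentan-2-yl]propanedioate (racemic) | CCCCCCCC1(CC(CC(C)=O)C(C(=O)OC)C(=O)OC)OCCO1 | intermediate
9 | methyl 6-[(2-heptyl-1,3-dioxolan-2-yl)methyl]-2,4-dioxocyclohexane-1-carboxylate (racemic, C1 and C6 epimerizable, present largely as enol forms) | CCCCCCCC1(CC2CC(=O)CC(=O)C2C(=O)OC)OCCO1 | intermediate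
10 | methyl 6-[(2-heptyl-1,3-dioxolan-2-yl)methyl]-4-methoxy-2-oxocyclohex-3-ene-1-carboxylate (racemic) | CCCCCCCC1(CC2CC(OC)=CC(=O)C2C(=O)OC)OCCO1 | intermediate
11 | methyl 6-[(2-heptyl-1,3-dioxolan-2-yl)methyl]-4-methoxy-2-oxo-1-(phenylselanyl)cyclohex-3-ene-1-carboxylate (racemic) | CCCCCCCC1(CC2CC(OC)=CC(=O)C2(C(=O)OC)[Se]c3ccccc3)OCCO1 | intermediate
12 | methyl 6-[(2-heptyl-1,3-dioxolan-2-yl)methyl]-4-methoxy-2-oxo-1-(phenylseleninyl)cyclohex-3-ene-1-carboxylate (racemic) | CCCCCCCC1(CC2CC(OC)=CC(=O)C2(C(=O)OC)[Se](=O)c3ccccc3)OCCO1 | intermediate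
13 | methyl 2-[(2-heptyl-1,3-dioxolan-2-yl)methyl]-6-hydroxy-4-methoxybenzoate | CCCCCCCC1(Cc2cc(OC)cc(O)c2C(=O)OC)OCCO1 | intermediate
14 | 2-[(2-heptyl-1,3-dioxolan-2-yl)methyl]-6-hydroxy-4-methoxybenzoic acid | CCCCCCCC1(Cc2cc(OC)cc(O)c2C(=O)O)OCCO1 | intermediate
15 | orsellinic acid (2,4-dihydroxy-6-methylbenzoic acid) | Cc1cc(O)cc(O)c1C(=O)O | starting material
16 | benzyl orsellinate (benzyl 2,4-dihydroxy-6-methylbenzoate) | Cc1cc(O)cc(O)c1C(=O)OCc2ccccc2 | intermediate
17 | benzyl 4-({2-[(2-heptyl-1,3-dioxolan-2-yl)methyl]-6-hydroxy-4-methoxybenzoyl}oxy)-2-hydroxy-6-methylbenzoate | CCCCCCCC1(Cc2cc(OC)cc(O)c2C(=O)Oc2cc(C)c(C(=O)OCc3ccccc3)c(O)c2)OCCO1 | intermediate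
18 | benzyl 2-hydroxy-4-{[2-hydroxy-4-methoxy-6-(2-oxononyl)benzoyl]oxy}-6-methylbenzoate | CCCCCCCC(=O)Cc1cc(OC)cc(O)c1C(=O)Oc1cc(C)c(C(=O)OCc2ccccc2)c(O)c1 | intermediate
19 | 2-hydroxy-4-{[2-hydroxy-4-methoxy-6-(2-oxononyl)benzoyl]oxy}-6-methylbenzoic acid (CNP0320117.0) | CCCCCCCC(=O)Cc1cc(OC)cc(O)c1C(=O)Oc1cc(C)c(C(=O)O)c(O)c1 | target

**Count**

Total: 11 steps. Longest linear sequence: 10 steps (steps 1–7 and 9–11); step 8 is a one-step branch.

**Steps most likely to fail**

Step 4. Before malonate adds, the enone may lose a proton from the γ-CH2 and then expel a dioxolane oxygen or shift its double bond out of conjugation. On heating, the Michael adduct may also revert faster than it closes. The fallback sets out from aldehyde 4 and pairs the partners the other way round. Wittig olefination with methyl (triphenylphosphoranylidene)acetate (CH2Cl2, rt) would give methyl (E)-4-(2-heptyl-1,3-dioxolan-2-yl)but-2-enoate F1, a much less γ-acidic acceptor. Methyl acetoacetate with NaOMe in MeOH (rt, then reflux) would add through its C2 carbon to give dimethyl 2-acetyl-3-[(2-heptyl-1,3-dioxolan-2-yl)methyl]pentanedioate F2. The acetyl methyl group of F2 closes onto the distal ester in the same flask (acetoacetate–enoate Michael–Dieckmann annulation). Cold acidification then gives dione 9, where the route is rejoined.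

Step 5. The acid catalyst may transfer the dioxolane to a dimethyl ketal or strip it, and part of the methylation may go to the C2 oxygen. The fallback sets out from dione 9, aromatizes first and methylates afterwards. TMSCl and Et3N in DMF would give methyl 6-[(2-heptyl-1,3-dioxolan-2-yl)methyl]-2,4-bis(trimethylsilyloxy)cyclohexa-1,3-diene-1-carboxylate F3. DDQ in toluene at rt would dehydrogenate this dihydroarene to methyl 2-[(2-heptyl-1,3-dioxolan-2-yl)methyl]-4,6-bis(trimethylsilyloxy)benzoate F4. K2CO3 in MeOH at 0 °C would cleave the aryl silyl ethers to methyl 2-[(2-heptyl-1,3-dioxolan-2-yl)methyl]-4,6-dihydroxybenzoate F5. MeI (1.05 equiv) with K2CO3 in refluxing acetone would then methylate only the free 4-OH, the 2-OH being chelated to the ester. This comes back at phenol 13 and also bypasses step 6.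

Step 9. Acylation by the hindered 2,6-disubstituted acid may be slow enough for the carbodiimide adduct to rearrange to an N-acylurea. The free 2-OH may be acylated to give oligomers, or a dioxolane oxygen may capture the activated carboxyl. The fallback sets out from phenol 13 and blocks the 2-OH before a stronger activation. BnBr and K2CO3 in DMF at 60 °C would give methyl 2-(benzyloxy)-6-[(2-heptyl-1,3-dioxolan-2-yl)methyl]-4-methoxybenzoate F6. KOH in DMSO–H2O at 100 °C would give 2-(benzyloxy)-6-[(2-heptyl-1,3-dioxolan-2-yl)methyl]-4-methoxybenzoic acid F7. Yamaguchi esterification (2,4,6-trichlorobenzoyl chloride, Et3N, THF; then 16, DMAP, toluene, rt) would give benzyl 4-({2-(benzyloxy)-6-[(2-heptyl-1,3-dioxolan-2-yl)methyl]-4-methoxybenzoyl}oxy)-2-hydroxy-6-methylbenzoate F8. 1 M HCl in THF would give benzyl 4-{[2-(benzyloxy)-4-methoxy-6-(2-oxononyl)benzoyl]oxy}-2-hydroxy-6-methylbenzoate F9. Hydrogenolysis (H2, Pd/C, EtOAc) would remove both benzyl groups and come back at target 19.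

Further compounds
F1 | step 4 | methyl (E)-4-(2-heptyl-1,3-dioxolan-2-yl)but-2-enoate | COC(=O)/C=C/CC1(CCCCCCC)OCCO1
F2 | step 4 | dimethyl 2-acetyl-3-[(2-heptyl-1,3-dioxolan-2-yl)methyl]pentanedioate | COC(=O)CC(CC1(CCCCCCC)OCCO1)C(C(C)=O)C(=O)OC
F3 | step 5 | methyl 6-[(2-heptyl-1,3-dioxolan-2-yl)methyl]-2,4-bis(trimethylsilyloxy)cyclohexa-1,3-diene-1-carboxylate | CCCCCCCC1(CC2CC(O[Si](C)(C)C)=CC(O[Si](C)(C)C)=C2C(=O)OC)OCCO1
F4 | step 5 | methyl 2-[(2-heptyl-1,3-dioxolan-2-yl)methyl]-4,6-bis(trimethylsilyloxy)benzoate | CCCCCCCC1(Cc2cc(O[Si](C)(C)C)cc(O[Si](C)(C)C)c2C(=O)OC)OCCO1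
F5 | step 5 | methyl 2-[(2-heptyl-1,3-dioxolan-2-yl)methyl]-4,6-dihydroxybenzoate | CCCCCCCC1(Cc2cc(O)cc(O)c2C(=O)OC)OCCO1
F6 | step 9 | methyl 2-(benzyloxy)-6-[(2-heptyl-1,3-dioxolan-2-yl)methyl]-4-methoxybenzoate | CCCCCCCC1(Cc2cc(OC)cc(OCc3ccccc3)c2C(=O)OC)OCCO1
F7 | step 9 | 2-(benzyloxy)-6-[(2-heptyl-1,3-dioxolan-2-yl)methyl]-4-methoxybenzoic acid | CCCCCCCC1(Cc2cc(OC)cc(OCc3ccccc3)c2C(=O)O)OCCO1
F8 | step 9 | benzyl 4-({2-(benzyloxy)-6-[(2-heptyl-1,3-dioxolan-2-yl)methyl]-4-methoxybenzoyl}oxy)-2-hydroxy-6-methylbenzoate | CCCCCCCC1(Cc2cc(OC)cc(OCc3ccccc3)c2C(=O)Oc2cc(C)c(C(=O)OCc3ccccc3)c(O)c2)OCCO1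
F9 | step 9 | benzyl 4-{[2-(benzyloxy)-4-methoxy-6-(2-oxononyl)benzoyl]oxy}-2-hydroxy-6-methylbenzoate | CCCCCCCC(=O)Cc1cc(OC)cc(OCc2ccccc2)c1C(=O)Oc1cc(C)c(C(=O)OCc2ccccc2)c(O)c1
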